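A direct plan would grow the depside outward from ring A: phenol A1 (methyl 4-hydroxy-2-methoxy-6-methylbenzoate) would be esterified with but-2-ynoic acid to aryl ynoate A2.
Ring B would be closed on A2 by a thermal Diels–Alder reaction with 1-methoxy-1,3-bis(trimethylsilyloxy)buta-1,3-diene A3 and loss of methanol, which would give resorcylate diol A4.
Butynoylation of the 4'-OH of A4 (to A5) and a second cycloaddition of A3 would then add ring C.
Weakest would be the two ring-forming cycloadditions: a β-methyl ynoate is a sluggish dienophile, whereas the ketene acetal diene is a strong nucleophile that could attack the aryl ester links and would decay at 110–130 °C.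
Next would be the mono-acylation of diol A4: only the hydrogen bond of the 2'-OH would separate two phenols, and the activated ynoate could end up on either oxygen or on both.
The steps that only supply A1 and A3 (protection, methylation and deprotection; two silylations) would add five steps without adding complexity.

The new route would treat each depside link Ar–C(=O)–O–Ar' as aryl halide + CO + phenol. All three rings enter as intact arenes with their oxygens differentiated before any ester exists; the free phenols of rings A and B come from sterically controlled C–H borylation/oxidation. The key step exploits that the ester carbonyl carbon C7' is a one-carbon bridge between C1' of ring B (flanked by 2'-O and 6'-CH3) and O4 of ring A: palladium would insert CO between bromide 11 (rings C and B) and phenol 10, forming the C1'–C7' and C7'–O4 bonds at once. No ring is built on an aryl ester, no diol is mono-acylated, and assembly runs from ring C to ring A.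

Key step: step 7

Assumption: 2-bromo-3-methylphenol and methyl 2-methoxy-6-methylbenzoate are taken as commercial. The target has no stereocentre, so no stereocontrol is needed. Ring B carries primed locants and ring C doubly primed ones.

Step 1
Reactants: 1 orcinol (5-methylbenzene-1,3-diol)
Product: 2 1,3-bis(benzyloxy)-5-methylbenzene
Conditions: BnBr (2.3 equiv), K2CO3 (3 equiv), DMF, 60 °C
Reagents that add atoms: benzyl bromide, BrCc1ccccc1
Why: Williamson etherification of both phenols of the symmetric diol, so no selectivity is needed.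

Step 2
Reactants: 2 1,3-bis(benzyloxy)-5-methylbenzene
Product: 3 1,5-bis(benzyloxy)-2-iodo-3-methylbenzene (ring C iodide)
Conditions: N-iodosuccinimide (1.05 equiv), MeCN, 0 °C to rt, dark
Reagents that add atoms: N-iodosuccinimide, O=C1CCC(=O)N1I
Why: Electrophilic aromatic iodination, which should take the position between one benzyloxy group and the methyl group in preference to the more crowded position between the two benzyloxy groups, as the corresponding dimethyl ether does, and so places iodine on the future C1''.

Step 3
Reactants: 4 2-bromo-3-methylphenol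
Product: 5 2-bromo-1-[(3,5-dimethylbenzyl)oxy]-3-methylbenzene
Conditions: 3,5-dimethylbenzyl bromide (1.1 equiv), K2CO3 (1.5 equiv), DMF, rt to 50 °C
Reagents that add atoms: 3,5-dimethylbenzyl bromide, Cc1cc(C)cc(CBr)c1
Why: Williamson etherification; the 3,5-dimethylbenzyl group is chosen because each of its aryl C–H bonds lies between two substituents, which should keep it inert in the borylation of step 4 (a plain benzyl group would be borylated), while it still leaves by hydrogenolysis.

Step 4
Reactants: 5 2-bromo-1-[(3,5-dimethylbenzyl)oxy]-3-methylbenzene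
Product: 7 4-bromo-3-[(3,5-dimethylbenzyl)oxy]-5-methylphenol (ring B bromophenol), via aryl pinacolboronate 6 (not isolated)
Conditions: B2pin2 (1.0 equiv), [Ir(OMe)(cod)]2 (1.5 mol%), 4,4'-di-tert-butyl-2,2'-bipyridine (3 mol%), THF, 60 °C; then KHSO5 (Oxone), acetone/H2O, rt
Reagents that add atoms: bis(pinacolato)diboron, CC1(C)OB(OC1(C)C)B1OC(C)(C)C(C)(C)O1 (boron of 6 only); potassium peroxymonosulfate, [K+].[O-]S(=O)(=O)OO (the phenol oxygen)
Why: Iridium-catalysed, sterically controlled C–H borylation followed by oxidation of the C–B bond in the same flask; C5 carries the only C–H bond without an ortho substituent, so the hydroxyl group should enter para to bromine and give ring B with its two oxygens already differentiated.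

Step 5
Reactants: 8 methyl 2-methoxy-6-methylbenzoate
Product: 10 methyl 4-hydroxy-2-methoxy-6-methylbenzoate (ring A phenol), via aryl pinacolboronate 9 (not isolated)
Conditions: B2pin2 (1.0 equiv), [Ir(OMe)(cod)]2 (1.5 mol%), 4,4'-di-tert-butyl-2,2'-bipyridine (3 mol%), THF, 60 °C; then KHSO5 (Oxone), acetone/H2O, rt
Reagents that add atoms: bis(pinacolato)diboron, CC1(C)OB(OC1(C)C)B1OC(C)(C)C(C)(C)O1 (boron of 9 only); potassium peroxymonosulfate, [K+].[O-]S(=O)(=O)OO (the phenol oxygen)
Why: The same iridium-catalysed C–H borylation/oxidation; of the three ring C–H bonds only the one at C4 has no ortho substituent, so the phenol should appear para to the ester without any protecting group.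

Step 6
Reactants: 3 1,5-bis(benzyloxy)-2-iodo-3-methylbenzene; 7 4-bromo-3-[(3,5-dimethylbenzyl)oxy]-5-methylphenol
Product: 11 4-bromo-3-[(3,5-dimethylbenzyl)oxy]-5-methylphenyl 2,4-bis(benzyloxy)-6-methylbenzoate (C–B bromide)
Conditions: 7 (1.2 equiv), CO (1 atm), PdCl2(PPh3)2 (5 mol%), Et3N (3 equiv), PhMe, 70 °C
Reagents that add atoms: carbon monoxide, [C-]#[O+]
Why: Palladium-catalysed aryloxycarbonylation (Heck-type carbonylation) of an aryl iodide, in which zerovalent palladium inserts into the C–I bond of 3, CO insertion gives the aroyl–palladium iodide and the aryloxide of 7 takes up the acyl group, while the crowded, electron-rich C–Br bonds of 7 and 11 should stay untouched by the triphenylphosphine catalyst at this temperature.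

Step 7
Reactants: 11 C–B bromide; 10 methyl 4-hydroxy-2-methoxy-6-methylbenzoate
Product: 12 methyl 4-({4-[(2,4-bis(benzyloxy)-6-methylbenzoyl)oxy]-2-[(3,5-dimethylbenzyl)oxy]-6-methylbenzoyl}oxy)-2-methoxy-6-methylbenzoate (protected tridepside)
Conditions: 10 (1.3 equiv), CO (5 bar), Pd(OAc)2 (5 mol%), Xantphos (7.5 mol%), Et3N (3 equiv), PhMe, 100 °C
Reagents that add atoms: carbon monoxide, [C-]#[O+]
Why: Oxidative addition of zerovalent palladium into the C–Br bond of 11, migratory insertion of CO (which relieves the strain of the doubly ortho-substituted aryl–palladium bond) and exchange of bromide for the aryloxide of 10 would give an aroyl(aryloxy)palladium complex, whose C–O reductive elimination releases ester 12. The closest known reaction type is the palladium-catalysed three-component aryloxycarbonylation of aryl bromides with phenols, here with the wide-bite-angle ligand Xantphos that is usual for ortho-substituted aryl bromides. No ring is closed and no stereocentre is formed. The C1'–C7' and C7'–O4 bonds arise in one operation and the ester oxygen is delivered at the metal, so the crowded carbonyl carbon between 2'-O and 6'-CH3 never has to pass through the tetrahedral intermediate of an acylation. The step needs carbonylation to win over direct C–O coupling to a diaryl ether, which the CO pressure should secure because insertion outruns C–O reductive elimination from an arylpalladium aryloxide, and it needs the C–B ester to survive the aryloxide of 10, which its two ortho substituents (2''-OBn and 6''-CH3) should secure. Only one carbon–halogen bond is present, and the methyl ester, the methyl ether and the benzyl-type ethers are inert to the catalyst.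

Step 8
Reactants: 12 protected tridepside
Product: 13 CNP0503951.0, methyl 4-({4-[(2,4-dihydroxy-6-methylbenzoyl)oxy]-2-hydroxy-6-methylbenzoyl}oxy)-2-methoxy-6-methylbenzoate
Conditions: H2 (1 atm), 10% Pd/C, EtOAc/THF, rt
Reagents that add atoms: none
Why: Hydrogenolysis of the two benzyl ethers and the 3,5-dimethylbenzyl ether over palladium on carbon under neutral conditions, which should leave both aryl ester links, the methyl ester and the methyl ether intact.

**Compound list**
1 | orcinol (5-methylbenzene-1,3-diol) | Cc1cc(O)cc(O)c1 | starting material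
2 | 1,3-bis(benzyloxy)-5-methylbenzene | Cc1cc(OCc2ccccc2)cc(OCc2ccccc2)c1 | intermediate
3 | 1,5-bis(benzyloxy)-2-iodo-3-methylbenzene | Cc1cc(OCc2ccccc2)cc(OCc2ccccc2)c1I | intermediate
4 | 2-bromo-3-methylphenol | Cc1cccc(O)c1Br | starting material
5 | 2-bromo-1-[(3,5-dimethylbenzyl)oxy]-3-methylbenzene | Cc1cc(C)cc(COc2cccc(C)c2Br)c1 | intermediate
6 | 2-{4-bromo-3-[(3,5-dimethylbenzyl)oxy]-5-methylphenyl}-4,4,5,5-tetramethyl-1,3,2-dioxaborolane | Cc1cc(C)cc(COc2cc(B3OC(C)(C)C(C)(C)O3)cc(C)c2Br)c1 | intermediate
7 | 4-bromo-3-[(3,5-dimethylbenzyl)oxy]-5-methylphenol | Cc1cc(C)cc(COc2cc(O)cc(C)c2Br)c1 | intermediate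
8 | methyl 2-methoxy-6-methylbenzoate | COC(=O)c1c(C)cccc1OC | starting material
9 | methyl 2-methoxy-6-methyl-4-(4,4,5,5-tetramethyl-1,3,2-dioxaborolan-2-yl)benzoate | COC(=O)c1c(C)cc(B2OC(C)(C)C(C)(C)O2)cc1OC | intermediate
10 | methyl 4-hydroxy-2-methoxy-6-methylbenzoate | COC(=O)c1c(C)cc(O)cc1OC | intermediate
11 | 4-bromo-3-[(3,5-dimethylbenzyl)oxy]-5-methylphenyl 2,4-bis(benzyloxy)-6-methylbenzoate | Cc1cc(C)cc(COc2cc(OC(=O)c3c(C)cc(OCc4ccccc4)cc3OCc3ccccc3)cc(C)c2Br)c1 | intermediate
12 | methyl 4-({4-[(2,4-bis(benzyloxy)-6-methylbenzoyl)oxy]-2-[(3,5-dimethylbenzyl)oxy]-6-methylbenzoyl}oxy)-2-methoxy-6-methylbenzoate | COC(=O)c1c(C)cc(OC(=O)c2c(C)cc(OC(=O)c3c(C)cc(OCc4ccccc4)cc3OCc3ccccc3)cc2OCc2cc(C)cc(C)c2)cc1OC | intermediate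
13 | CNP0503951.0, methyl 4-({4-[(2,4-dihydroxy-6-methylbenzoyl)oxy]-2-hydroxy-6-methylbenzoyl}oxy)-2-methoxy-6-methylbenzoate | COC(=O)c1c(C)cc(OC(=O)c2c(C)cc(OC(=O)c3c(C)cc(O)cc3O)cc2O)cc1OC | target

Total step count: 8. Longest linear sequence: 5 steps (1 → 2 → 3 → 11 → 12 → 13, or 4 → 5 → 7 → 11 → 12 → 13).

Steps most likely to fail:

1. Step 7. Oxidative addition into the C–Br bond between two ortho substituents may be slow under CO, so that catalyst decay, hydrodebromination or aryloxide attack on the existing ester link could compete. The fallback would set out from 7 and come back at 12; it makes the ring B carboxyl from an aryllithium and CO2 and leaves the only palladium step to an aryl iodide. Silylation of 7 (TIPSCl, imidazole, DMF) would give [4-bromo-3-[(3,5-dimethylbenzyl)oxy]-5-methylphenoxy]triisopropylsilane F1. Bromine–lithium exchange (n-BuLi, THF, −78 °C) and quenching with CO2 would give 2-[(3,5-dimethylbenzyl)oxy]-6-methyl-4-(triisopropylsilyloxy)benzoic acid F2. Mixed-anhydride esterification of F2 with phenol 10 (trifluoroacetic anhydride, PhMe, rt) would give methyl 4-({2-[(3,5-dimethylbenzyl)oxy]-6-methyl-4-(triisopropylsilyloxy)benzoyl}oxy)-2-methoxy-6-methylbenzoate F3. Desilylation (TBAF, AcOH, THF, 0 °C) would give methyl 4-({2-[(3,5-dimethylbenzyl)oxy]-4-hydroxy-6-methylbenzoyl}oxy)-2-methoxy-6-methylbenzoate F4. Carbonylative coupling of F4 with iodide 3 under the conditions of step 6 would then give 12.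

2. Step 6. Selectivity between the C–I bond and the C–Br bonds may erode and give oligomers, or slow capture of the crowded aroyl–palladium intermediate may lead to hydrodeiodination. The fallback would set out from 3 and come back at 11. Iodine–magnesium exchange (i-PrMgCl·LiCl, THF, −20 °C) and CO2 would give 2,4-bis(benzyloxy)-6-methylbenzoic acid F5, and esterification of F5 with phenol 7 through the mixed trifluoroacetic anhydride (trifluoroacetic anhydride, PhMe, rt) would give 11.

3. Step 4. Borylation of the electron-rich bromoarene may stall, part of the C–Br bond may be lost, or the electron-rich phenol may be over-oxidized in the peroxide stage. The fallback would set out from 1 and come back at 7. Mono-alkylation of excess orcinol with 3,5-dimethylbenzyl bromide (K2CO3, DMF) would give 3-[(3,5-dimethylbenzyl)oxy]-5-methylphenol F6, and bromination para to the free hydroxyl group (n-Bu4NBr3, CH2Cl2/MeOH, rt) would give 7 after separation from its regioisomers.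

Further compounds
F1 | step 7 | [4-bromo-3-[(3,5-dimethylbenzyl)oxy]-5-methylphenoxy]triisopropylsilane | Cc1cc(C)cc(COc2cc(O[Si](C(C)C)(C(C)C)C(C)C)cc(C)c2Br)c1
F2 | step 7 | 2-[(3,5-dimethylbenzyl)oxy]-6-methyl-4-(triisopropylsilyloxy)benzoic acid | Cc1cc(C)cc(COc2cc(O[Si](C(C)C)(C(C)C)C(C)C)cc(C)c2C(=O)O)c1
F3 | step 7 | methyl 4-({2-[(3,5-dimethylbenzyl)oxy]-6-methyl-4-(triisopropylsilyloxy)benzoyl}oxy)-2-methoxy-6-methylbenzoate | COC(=O)c1c(C)cc(OC(=O)c2c(C)cc(O[Si](C(C)C)(C(C)C)C(C)C)cc2OCc2cc(C)cc(C)c2)cc1OC
F4 | step 7 | methyl 4-({2-[(3,5-dimethylbenzyl)oxy]-4-hydroxy-6-methylbenzoyl}oxy)-2-methoxy-6-methylbenzoate | COC(=O)c1c(C)cc(OC(=O)c2c(C)cc(O)cc2OCc2cc(C)cc(C)c2)cc1OC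
F5 | step 6 | 2,4-bis(benzyloxy)-6-methylbenzoic acid | Cc1cc(OCc2ccccc2)cc(OCc2ccccc2)c1C(=O)O
F6 | step 4 | 3-[(3,5-dimethylbenzyl)oxy]-5-methylphenol | Cc1cc(C)cc(COc2cc(C)cc(O)c2)c1
A1 | direct plan | methyl 4-hydroxy-2-methoxy-6-methylbenzoate | COC(=O)c1c(C)cc(O)cc1OC
A2 | direct plan | methyl 4-(but-2-ynoyloxy)-2-methoxy-6-methylbenzoate | COC(=O)c1c(C)cc(OC(=O)C#CC)cc1OC
A3 | direct plan | (Z)-1-methoxy-1,3-bis(trimethylsilyloxy)buta-1,3-diene | CO/C(O[Si](C)(C)C)=C/C(O[Si](C)(C)C)=C
A4 | direct plan | methyl 4-[(2,4-dihydroxy-6-methylbenzoyl)oxy]-2-methoxy-6-methylbenzoate | COC(=O)c1c(C)cc(OC(=O)c2c(C)cc(O)cc2O)cc1OC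
A5 | direct plan | methyl 4-{[4-(but-2-ynoyloxy)-2-hydroxy-6-methylbenzoyl]oxy}-2-methoxy-6-methylbenzoate | COC(=O)c1c(C)cc(OC(=O)c2c(C)cc(OC(=O)C#CC)cc2O)cc1OC
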